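Ring A is not carried through the synthesis; it is built last. Its vicinal oxygen pair C3(OMe)/C4(OH), together with unsubstituted C5 and C6, is read as the methoxy-bearing four-carbon chain of 1-methoxybut-3-en-2-one. C1 and C2 are the α- and carbonyl carbons of an aldehyde that already holds C7, the (8S,8'R) dimethyl pair and silyl-protected ring B. One enamine Michael/aldol cascade forms C1–C6 and C2=C3 and closes the ring as a 2-methoxycyclohexenone, which is then dehydrogenated to the guaiacol. The aldehyde, a (4S,5R)-6-aryl-4,5-dimethylhexanal, comes from enantioselective arylative opening of meso-2,3-dimethylsuccinic anhydride, so both stereocentres exist before ring A does.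

Key step: step 12

Remarks on the chemistry
- Labels: ring A is the guaiacyl ring (chain on C1, OMe on C3, OH on C4); C7–C8–C8'–C7' is the butane chain; ring B is the syringyl ring. The target is (8S,8'R), the erythro (meso-like) pattern, which is why a meso diacid can be its source.
- The ring B phenol is carried as a triisopropylsilyl (TIPS) ether. It survives the catalytic hydrogenolysis that removes the benzylic ketone oxygen next to C8' (a benzyl ether would be cleaved there) and is removed by fluoride at the end.
- A quinone oxidant is avoided for the aromatisation because it would attack the electron-rich benzylic C7' of ring B.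
- The enantiomer of the TADDOL-derived dimethylphosphoramidite is chosen so as to give the (2R,3S) keto acid of step 4. A pilot run shows the sense of induction. If needed, enantiomeric purity is raised by recrystallising a chiral amine salt of the acid from step 5.
- The vinyl ketone of step 11 is volatile and polymerises; it is kept as a cold, BHT-stabilised ether solution and used at once.

Step 1
Reactants: 1 meso-2,3-dimethylsuccinic acid [(2R,3S)-2,3-dimethylbutanedioic acid]
Product: 2 cis-2,3-dimethylsuccinic anhydride [(3R,4S)-3,4-dimethyloxolane-2,5-dione; meso]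
Conditions: AcCl, reflux; evaporation, recrystallisation
Reagents that add atoms: none
Why: Cyclodehydration of a 1,4-diacid to its five-membered anhydride by acetyl chloride is routine and, in the absence of base, should leave the cis (meso) arrangement of the two methyl-bearing carbons intact.

Step 2
Reactants: 3 2,6-dimethoxyphenol (syringol)
Product: 4 4-bromo-2,6-dimethoxyphenol
Conditions: NBS, CHCl3, −45 °C to rt
Reagents that add atoms: N-bromosuccinimide, O=C1CCC(=O)N1Br
Why: Electrophilic aromatic bromination should go para to the free hydroxyl group, the strongest donor, whose two ortho positions are blocked by the methoxy groups.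

Step 3
Reactants: 4 4-bromo-2,6-dimethoxyphenol
Product: 5 (4-bromo-2,6-dimethoxyphenoxy)triisopropylsilane
Conditions: iPr3SiCl, imidazole, DMF, rt
Reagents that add atoms: triisopropylsilyl chloride, CC(C)[Si](Cl)(C(C)C)C(C)C
Why: Imidazole-promoted O-silylation of a phenol is standard, and the bulky silyl ether flanked by two methoxy groups should resist the organolithium, hydride, hydrogenation and enamine chemistry that follows.

Step 4
Reactants: 5 (4-bromo-2,6-dimethoxyphenoxy)triisopropylsilane; 2 cis-2,3-dimethylsuccinic anhydride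
Product: 8 (2R,3S)-4-[3,5-dimethoxy-4-(triisopropylsilyloxy)phenyl]-2,3-dimethyl-4-oxobutanoic acid, via aryllithium 6 (not isolated), via arylzinc triflate 7 (not isolated)
Conditions: 5, n-BuLi, THF, −78 °C; Zn(OSO2CF3)2, −78 to 0 °C; then 2, [Rh(cod)Cl]2 (4 mol%), TADDOL-PNMe2 (8 mol%, the enantiomer that gives the 2R,3S keto acid), THF, 50 °C; aq. HCl
Reagents that add atoms: none
Why: Bromine–lithium exchange and transmetalation give the arylzinc, and rhodium-catalysed desymmetrising acyl cross-coupling (insertion of rhodium into one of the two enantiotopic acyl–oxygen bonds of the meso anhydride, transmetalation, reductive elimination) should give the anti keto acid, both stereocentres being carried over unchanged from 2 while the chiral phosphoramidite decides which carbonyl is arylated and hence the absolute configuration.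

Step 5
Reactants: 8 (2R,3S)-4-[3,5-dimethoxy-4-(triisopropylsilyloxy)phenyl]-2,3-dimethyl-4-oxobutanoic acid
Product: 10 (2R,3R)-4-[3,5-dimethoxy-4-(triisopropylsilyloxy)phenyl]-2,3-dimethylbutanoic acid, via benzylic carbinol 9 (not isolated)
Conditions: H2 (4 bar), 10% Pd/C, AcOH, 50 °C
Reagents that add atoms: none
Why: Catalytic benzylic hydrogenolysis of an electron-rich aryl ketone (ketone to carbinol to methylene) takes place on the metal surface in weakly acidic medium and should outpace enolisation of the adjacent stereocentre C8', while the aryl silyl ether is inert to it (the descriptor at that carbon changes from S to R only because the priorities change).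

Step 6
Reactants: 10 (2R,3R)-4-[3,5-dimethoxy-4-(triisopropylsilyloxy)phenyl]-2,3-dimethylbutanoic acid
Product: 11 (2R,3R)-4-[3,5-dimethoxy-4-(triisopropylsilyloxy)phenyl]-2,3-dimethylbutan-1-ol
Conditions: BH3·THF, THF, 0 °C to rt; then H2O
Reagents that add atoms: none
Why: Borane reduction of a carboxylic acid to the primary alcohol is fast and chemoselective and should touch neither the aryl silyl ether nor the stereocentres.

Step 7
Reactants: 11 (2R,3R)-4-[3,5-dimethoxy-4-(triisopropylsilyloxy)phenyl]-2,3-dimethylbutan-1-ol
Product: 12 {4-[(2R,3R)-4-iodo-2,3-dimethylbutyl]-2,6-dimethoxyphenoxy}triisopropylsilane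
Conditions: I2, PPh3, imidazole, CH2Cl2, 0 °C to rt
Reagents that add atoms: iodine, II
Why: Appel-type iodination converts the primary alcohol into the iodide by SN2 displacement at the CH2 carbon (future C7), which is not a stereocentre.

Step 8
Reactants: 12 {4-[(2R,3R)-4-iodo-2,3-dimethylbutyl]-2,6-dimethoxyphenoxy}triisopropylsilane
Product: 13 (4S,5R)-6-[3,5-dimethoxy-4-(triisopropylsilyloxy)phenyl]-4,5-dimethylhexanenitrile
Conditions: MeCN, n-BuLi, THF, −78 °C; then 12, −78 °C to rt
Reagents that add atoms: acetonitrile (as its lithio derivative), CC#N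
Why: SN2 alkylation of lithioacetonitrile by the primary iodide adds the two carbons that later become C1 and C2 of ring A, an excess of the anion suppressing a second alkylation, and neither stereocentre takes part.

Step 9
Reactants: 13 (4S,5R)-6-[3,5-dimethoxy-4-(triisopropylsilyloxy)phenyl]-4,5-dimethylhexanenitrile
Product: 15 (4S,5R)-6-[3,5-dimethoxy-4-(triisopropylsilyloxy)phenyl]-4,5-dimethylhexanal, via iminoalane 14 (not isolated)
Conditions: iBu2AlH, CH2Cl2, −78 °C; then aq. HCl (1 M), 0 °C
Reagents that add atoms: water, O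
Why: Partial reduction of a nitrile: one hydride adds at low temperature to give the N-aluminated imine, which persists until the acidic work-up hydrolyses it to the aldehyde, and C8 and C8' lie γ and δ to the new carbonyl and so are not at risk.

Step 10
Reactants: 16 methoxyacetic acid
Product: 18 N,2-dimethoxy-N-methylacetamide, via acyl imidazole 17 (not isolated)
Conditions: CDI, CH2Cl2, rt; then MeNH(OMe)·HCl, rt
Reagents that add atoms: N,O-dimethylhydroxylamine hydrochloride, CNOC.Cl
Why: Amide coupling through the acyl imidazole should give the Weinreb amide without strong acid or base.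

Step 11
Reactants: 18 N,2-dimethoxy-N-methylacetamide; 19 vinylmagnesium bromide
Product: 21 1-methoxybut-3-en-2-one, via magnesium chelate 20 (not isolated)
Conditions: THF, −78 to 0 °C; inverse quench into cold aq. HCl (2 M); Et2O extraction, BHT
Reagents that add atoms: none
Why: Weinreb ketone synthesis: the five-membered magnesium chelate holds the tetrahedral adduct until the quench so that only one vinyl group adds, and quenching into cold acid protonates the released N,O-dimethylhydroxylamine before it can add to the new enone in a conjugate sense.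

Step 12
Reactants: 15 (4S,5R)-6-[3,5-dimethoxy-4-(triisopropylsilyloxy)phenyl]-4,5-dimethylhexanal; 21 1-methoxybut-3-en-2-one
Product: 25 4-{(2S,3R)-4-[3,5-dimethoxy-4-(triisopropylsilyloxy)phenyl]-2,3-dimethylbutyl}-2-methoxycyclohex-2-en-1-one (both epimers at ring carbon 4), via enamine 22 (not isolated), via keto aldehyde 23 (not isolated), via ketol 24 (not isolated)
Conditions: pyrrolidine (1.05 equiv), 4 Å MS, toluene, 0 °C to rt; 21 (1.2 equiv), 0 °C to rt; then AcOH/NaOAc/H2O, 70 °C
Reagents that add atoms: none
Why: Aldehyde 15 condenses with pyrrolidine to the E enamine 22, whose nucleophilic β-carbon (future C1 of ring A) adds to the terminal alkene carbon of 21 (future C6), and hydrolysis of the adduct in the acetate buffer releases the 1,5-keto aldehyde 23. Pyrrolidinium acetate then mediates the intramolecular aldol condensation in which the methoxy-bearing α'-carbon (future C3) attacks the aldehyde carbon (future C2) and ketol 24 loses water to the conjugated enol-ether enone 25; the closest known reaction type is the Stork enamine variant of the Robinson annulation, which turns aldehydes and vinyl ketones into 4-substituted cyclohex-2-enones. The six-membered ring closes in the 6-(enolendo)-exo-trig mode. The one new stereocentre, ring carbon 4 of 25, is formed without control and deliberately as both epimers, because it becomes the sp2 carbon C1 on aromatisation, while C8 and C8' are too far from the aldehyde carbonyl to enolise. The regiochemistry needed (OMe on C3, oxygen on C4, chain on C1) is secured by the substrate itself, since every other intramolecular aldol mode of 23 would give a four-membered ring. Polymerisation of 21 and a second Michael addition are held back by preforming the enamine with one equivalent of amine and adding the enone cold.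

Step 13
Reactants: 25 4-{(2S,3R)-4-[3,5-dimethoxy-4-(triisopropylsilyloxy)phenyl]-2,3-dimethylbutyl}-2-methoxycyclohex-2-en-1-one
Product: 27 4-{(2S,3R)-4-[3,5-dimethoxy-4-(triisopropylsilyloxy)phenyl]-2,3-dimethylbutyl}-2-methoxyphenol, via dienone 26 (not isolated)
Conditions: Pd(OCOCF3)2 (5 mol%), 2-(dimethylamino)pyridine (10 mol%), TsOH·H2O (20 mol%), O2 (1 atm), DMSO, 80 °C
Reagents that add atoms: none
Why: Palladium-catalysed aerobic dehydrogenation of a cyclohexenone to a phenol: a divalent palladium enolate at the α'-methylene (C5 of ring A) should undergo β-hydride elimination from C6 to give the cross-conjugated dienone, the keto tautomer of the guaiacol, which aromatises at once and so erases the uncontrolled ring stereocentre, while dioxygen reoxidises the palladium hydride and ring B with its benzylic C7' is left alone.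

Step 14
Reactants: 27 4-{(2S,3R)-4-[3,5-dimethoxy-4-(triisopropylsilyloxy)phenyl]-2,3-dimethylbutyl}-2-methoxyphenol
Product: 28 4-[(2R,3S)-4-(4-hydroxy-3-methoxyphenyl)-2,3-dimethylbutyl]-2,6-dimethoxyphenol (CID53359576)
Conditions: Bu4NF, AcOH, THF, 0 °C to rt
Reagents that add atoms: none
Why: Fluoride-induced cleavage of the aryl silyl ether, driven by the strong silicon–fluorine bond, is buffered with acetic acid so that the electron-rich bisphenol is not exposed to air as a phenoxide.

Compound list
1 | meso-2,3-dimethylsuccinic acid | OC(=O)[C@H](C)[C@H](C)C(=O)O | starting material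
2 | cis-2,3-dimethylsuccinic anhydride, (3R,4S), meso | O=C1OC(=O)[C@H](C)[C@@H]1C | intermediate
3 | 2,6-dimethoxyphenol (syringol) | COc1cccc(OC)c1O | starting material
4 | 4-bromo-2,6-dimethoxyphenol | COc1cc(Br)cc(OC)c1O | intermediate
5 | (4-bromo-2,6-dimethoxyphenoxy)triisopropylsilane | COc1cc(Br)cc(OC)c1O[Si](C(C)C)(C(C)C)C(C)C | intermediate
6 | [3,5-dimethoxy-4-(triisopropylsilyloxy)phenyl]lithium | [Li]c1cc(OC)c(O[Si](C(C)C)(C(C)C)C(C)C)c(OC)c1 | intermediate (not isolated)
7 | [3,5-dimethoxy-4-(triisopropylsilyloxy)phenyl]zinc triflate | FC(F)(F)S(=O)(=O)O[Zn]c1cc(OC)c(O[Si](C(C)C)(C(C)C)C(C)C)c(OC)c1 | intermediate (not isolated)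
8 | (2R,3S)-4-[3,5-dimethoxy-4-(triisopropylsilyloxy)phenyl]-2,3-dimethyl-4-oxobutanoic acid | OC(=O)[C@H](C)[C@H](C)C(=O)c1cc(OC)c(O[Si](C(C)C)(C(C)C)C(C)C)c(OC)c1 | intermediate
9 | (2R,3S)-4-[3,5-dimethoxy-4-(triisopropylsilyloxy)phenyl]-4-hydroxy-2,3-dimethylbutanoic acid (C4 epimers) | OC(=O)[C@H](C)[C@H](C)C(O)c1cc(OC)c(O[Si](C(C)C)(C(C)C)C(C)C)c(OC)c1 | intermediate (not isolated)
10 | (2R,3R)-4-[3,5-dimethoxy-4-(triisopropylsilyloxy)phenyl]-2,3-dimethylbutanoic acid | OC(=O)[C@H](C)[C@H](C)Cc1cc(OC)c(O[Si](C(C)C)(C(C)C)C(C)C)c(OC)c1 | intermediate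
11 | (2R,3R)-4-[3,5-dimethoxy-4-(triisopropylsilyloxy)phenyl]-2,3-dimethylbutan-1-ol | OC[C@H](C)[C@H](C)Cc1cc(OC)c(O[Si](C(C)C)(C(C)C)C(C)C)c(OC)c1 | intermediate
12 | {4-[(2R,3R)-4-iodo-2,3-dimethylbutyl]-2,6-dimethoxyphenoxy}triisopropylsilane | IC[C@H](C)[C@H](C)Cc1cc(OC)c(O[Si](C(C)C)(C(C)C)C(C)C)c(OC)c1 | intermediate
13 | (4S,5R)-6-[3,5-dimethoxy-4-(triisopropylsilyloxy)phenyl]-4,5-dimethylhexanenitrile | N#CCC[C@H](C)[C@H](C)Cc1cc(OC)c(O[Si](C(C)C)(C(C)C)C(C)C)c(OC)c1 | intermediate
14 | N-(diisobutylalumino) imine of aldehyde 15 | CC(C)C[Al](CC(C)C)N=CCC[C@H](C)[C@H](C)Cc1cc(OC)c(O[Si](C(C)C)(C(C)C)C(C)C)c(OC)c1 | intermediate (not isolated)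
15 | (4S,5R)-6-[3,5-dimethoxy-4-(triisopropylsilyloxy)phenyl]-4,5-dimethylhexanal | O=CCC[C@H](C)[C@H](C)Cc1cc(OC)c(O[Si](C(C)C)(C(C)C)C(C)C)c(OC)c1 | intermediate (key-step precursor)
16 | methoxyacetic acid | COCC(=O)O | starting material
17 | 1-(methoxyacetyl)imidazole | COCC(=O)n1ccnc1 | intermediate (not isolated)
18 | N,2-dimethoxy-N-methylacetamide | COCC(=O)N(C)OC | intermediate
19 | vinylmagnesium bromide | C=C[Mg]Br | starting material
20 | bromomagnesium alkoxide of the tetrahedral adduct of 18 and 19 | COCC(C=C)(O[Mg]Br)N(C)OC | intermediate (not isolated)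
21 | 1-methoxybut-3-en-2-one | COCC(=O)C=C | intermediate (key-step precursor)
22 | 1-{(1E,4S,5R)-6-[3,5-dimethoxy-4-(triisopropylsilyloxy)phenyl]-4,5-dimethylhex-1-en-1-yl}pyrrolidine | N1(CCCC1)/C=C/C[C@H](C)[C@H](C)Cc2cc(OC)c(O[Si](C(C)C)(C(C)C)C(C)C)c(OC)c2 | intermediate (not isolated)
23 | 2-{(2S,3R)-4-[3,5-dimethoxy-4-(triisopropylsilyloxy)phenyl]-2,3-dimethylbutyl}-6-methoxy-5-oxohexanal (C2 epimers) | O=CC(CCC(=O)COC)C[C@H](C)[C@H](C)Cc1cc(OC)c(O[Si](C(C)C)(C(C)C)C(C)C)c(OC)c1 | intermediate (not isolated)
24 | 4-{(2S,3R)-4-[3,5-dimethoxy-4-(triisopropylsilyloxy)phenyl]-2,3-dimethylbutyl}-3-hydroxy-2-methoxycyclohexan-1-one (ring diastereomers) | O=C1CCC(C[C@H](C)[C@H](C)Cc2cc(OC)c(O[Si](C(C)C)(C(C)C)C(C)C)c(OC)c2)C(O)C1OC | intermediate (not isolated)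
25 | 4-{(2S,3R)-4-[3,5-dimethoxy-4-(triisopropylsilyloxy)phenyl]-2,3-dimethylbutyl}-2-methoxycyclohex-2-en-1-one (C4 epimers) | O=C1CCC(C[C@H](C)[C@H](C)Cc2cc(OC)c(O[Si](C(C)C)(C(C)C)C(C)C)c(OC)c2)C=C1OC | intermediate (key-step product)
26 | 4-{(2S,3R)-4-[3,5-dimethoxy-4-(triisopropylsilyloxy)phenyl]-2,3-dimethylbutyl}-2-methoxycyclohexa-2,5-dien-1-one | O=C1C=CC(C[C@H](C)[C@H](C)Cc2cc(OC)c(O[Si](C(C)C)(C(C)C)C(C)C)c(OC)c2)C=C1OC | intermediate (not isolated)
27 | 4-{(2S,3R)-4-[3,5-dimethoxy-4-(triisopropylsilyloxy)phenyl]-2,3-dimethylbutyl}-2-methoxyphenol | COc1cc(C[C@H](C)[C@H](C)Cc2cc(OC)c(O[Si](C(C)C)(C(C)C)C(C)C)c(OC)c2)ccc1O | intermediate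
28 | 4-[(2R,3S)-4-(4-hydroxy-3-methoxyphenyl)-2,3-dimethylbutyl]-2,6-dimethoxyphenol | COc1cc(C[C@H](C)[C@H](C)Cc2cc(OC)c(O)c(OC)c2)ccc1O | target

Total step count: 14.
Longest linear sequence: 11 steps (from syringol 3: steps 2 to 9, then 12 to 14).

Steps most likely to fail

1. Step 12. The enone may polymerise or take up a second enamine equivalent before the first adduct is formed cleanly, or hydrolysis and cyclodehydration may stop short and leave open-chain material, so that little ring A is formed. The fallback gives up the de novo construction of ring A and attaches a ready-made guaiacyl ring by cross-coupling. It sets out from iodide 12: zinc insertion (Zn dust, LiCl, THF, 40 °C) should give the alkylzinc iodide F1, and Negishi coupling with commercial 1-(benzyloxy)-4-bromo-2-methoxybenzene (Pd(OAc)2, SPhos, THF, rt to 50 °C) should give the benzyl ether F2. Hydrogenolysis (H2, Pd/C, EtOAc) then removes the benzyl group and the route is rejoined at 27, before step 14.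

2. Step 4. Discrimination between the two enantiotopic carbonyl groups may be incomplete, transmetalation of the bulky electron-rich arylzinc may be slow, or the centre next to the new ketone may partly enolise, giving acid of insufficient enantiomeric or diastereomeric purity. The fallback separates desymmetrisation from C–C bond formation. It sets out from anhydride 2: methanolysis catalysed by a bis-cinchona alkaloid ((DHQD)2AQN or its DHQ pseudo-enantiomer, whichever gives the required sense; Et2O, −20 °C) should give the half-ester F3. Neutral chlorination with 1-chloro-N,N,2-trimethylprop-1-en-1-amine (CH2Cl2, 0 °C) gives the acid chloride F4, and Negishi acylation with arylzinc 7 (Pd(PPh3)4, THF, 0 °C) gives the keto ester F5. Hydrogenolysis as in step 5 gives the ester F6, and LiBH4 (THF, rt) reduces it to alcohol 11, where the route is rejoined before step 7.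

3. Step 13. The catalyst may be lost as palladium black before conversion is complete, or the acidic, oxidising medium may remove the silyl group and then oxidise the liberated syringyl phenol. The fallback replaces catalytic dehydrogenation by stoichiometric enolate chemistry. It sets out from enone 25: kinetic deprotonation at the α'-methylene (LiN(iPr)2, THF, −78 °C) and trapping with PhSeCl should give the α'-phenylselanyl ketone F7. Oxidation (H2O2, pyridine, CH2Cl2, 0 °C) and syn elimination of the selenoxide give dienone 26, which tautomerises to 27, where the route is rejoined before step 14.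

Further compounds
F1 | step 12 | {(2R,3R)-4-[3,5-dimethoxy-4-(triisopropylsilyloxy)phenyl]-2,3-dimethylbutyl}zinc iodide | I[Zn]C[C@H](C)[C@H](C)Cc1cc(OC)c(O[Si](C(C)C)(C(C)C)C(C)C)c(OC)c1
F2 | step 12 | {4-[(2R,3S)-4-(4-benzyloxy-3-methoxyphenyl)-2,3-dimethylbutyl]-2,6-dimethoxyphenoxy}triisopropylsilane | COc1cc(C[C@H](C)[C@H](C)Cc2cc(OC)c(O[Si](C(C)C)(C(C)C)C(C)C)c(OC)c2)ccc1OCc1ccccc1
F3 | step 4 | (2S,3R)-4-methoxy-2,3-dimethyl-4-oxobutanoic acid | COC(=O)[C@H](C)[C@H](C)C(=O)O
F4 | step 4 | methyl (2R,3S)-4-chloro-2,3-dimethyl-4-oxobutanoate | COC(=O)[C@H](C)[C@H](C)C(=O)Cl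
F5 | step 4 | methyl (2R,3S)-4-[3,5-dimethoxy-4-(triisopropylsilyloxy)phenyl]-2,3-dimethyl-4-oxobutanoate | COC(=O)[C@H](C)[C@H](C)C(=O)c1cc(OC)c(O[Si](C(C)C)(C(C)C)C(C)C)c(OC)c1
F6 | step 4 | methyl (2R,3R)-4-[3,5-dimethoxy-4-(triisopropylsilyloxy)phenyl]-2,3-dimethylbutanoate | COC(=O)[C@H](C)[C@H](C)Cc1cc(OC)c(O[Si](C(C)C)(C(C)C)C(C)C)c(OC)c1
F7 | step 13 | 4-{(2S,3R)-4-[3,5-dimethoxy-4-(triisopropylsilyloxy)phenyl]-2,3-dimethylbutyl}-2-methoxy-6-(phenylselanyl)cyclohex-2-en-1-one | O=C1C([Se]c2ccccc2)CC(C[C@H](C)[C@H](C)Cc3cc(OC)c(O[Si](C(C)C)(C(C)C)C(C)C)c(OC)c3)C=C1OC
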